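The six-membered ring of the longipinene core is cut at C1–C11 and C3–C4. What remains is a three-carbon piece (C1–C2=C3 with its methyl) and the cyclobutane C4–C5–C11–C10, whose 1,3-related carbons C4 and C11 are joined as the central bond of a bicyclo[1.1.0]butane. With ketals at C7 and C9 that tricycle has a mirror plane, so a single catalyst-controlled (3+3) annulation with the vinylcarbene from 3-diazobut-1-ene forms the ring, both bonds and all four cyclobutane stereocentres. The precursor is an achiral bridged bicyclobutane carrying a dioxolane at C7 and a more labile dimethyl ketal at C9, which lets the two ketones be unmasked one after the other.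

Key step: step 9

Remarks
- Atom numbers are those of the longipinane skeleton: C1 ketone, C2=C3 (methyl on C3), cyclobutane C4–C5–C11–C10, C6 gem-dimethyl, C7 (isovalerate), C8, C9 (senecioate), C10 (methyl).
- Compounds 3–10 are racemic and drawn as one enantiomer; 11 is achiral; from 17 on all compounds are single enantiomers.
- The sense of induction of Rh2(PTAD)4 in this new reaction cannot be predicted, so which bridgehead it engages is to be established on the first run.

Step 1
Reactants: 1 furan; 2 3-bromo-3-methylbutan-2-one
Product: 3 racemic 2,2-dimethyl-8-oxabicyclo[3.2.1]oct-6-en-3-one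
Conditions: furan (excess), Et3N, CF3CH2OH, 0 °C to rt
Reagents that add atoms: none
Why: Base-induced loss of HBr from 2 gives the 1,1-dimethyl-2-oxyallyl cation, which undergoes the oxyallyl–furan (4+3) cycloaddition; the two bridgehead centres are necessarily cis and the adduct is racemic.

Step 2
Reactants: 3 racemic 2,2-dimethyl-8-oxabicyclo[3.2.1]oct-6-en-3-one
Product: 4 racemic ethylene ketal of 3 (dioxolane on C7)
Conditions: (TMSOCH2)2, TMSOTf (5 mol %), CH2Cl2, −78 to −20 °C; pyridine quench
Reagents that add atoms: 1,2-bis(trimethylsilyloxy)ethane, C[Si](C)(C)OCCO[Si](C)(C)C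
Why: Silyl-triflate-catalysed ketalisation with the bis-silyl ether of the diol copes with the hindered α,α-dimethyl ketone at low temperature and leaves the allylic ether bridge untouched; no stereocentre changes.

Step 3
Reactants: 4 racemic ethylene ketal of 3
Product: 5 racemic cis-6,6,9-trimethyl-1,4-dioxaspiro[4.6]undec-7-en-10-ol (C9 hydroxyl and C10 methyl cis, C4=C5 alkene)
Conditions: MeLi (5 equiv), TMEDA, Et2O, 0 °C to reflux; H2O
Reagents that add atoms: methyllithium, [Li]C
Why: Ring opening of the oxabicyclic alkene by carbolithiation and β-alkoxide elimination (overall syn SN2′) should deliver the methyl on the exo face to the alkene carbon remote from the gem-dimethyl group (C10) and break the C5–O bond, so the C9 oxygen and C10 methyl end up cis.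

Step 4
Reactants: 5 racemic cis-cycloheptenol
Product: 6 racemic 6,6,9-trimethyl-1,4-dioxaspiro[4.6]undec-7-en-10-one (C9 ketone, C10–H, C4=C5)
Conditions: Dess–Martin periodinane, NaHCO3, CH2Cl2, 0 °C to rt
Reagents that add atoms: none
Why: Buffered Dess–Martin oxidation is neutral enough to keep the β,γ-alkene out of conjugation; C10 is now the only stereocentre and its configuration is immaterial because it is equilibrated in step 5.

Step 5
Reactants: 6 racemic β,γ-unsaturated ketone
Product: 8 racemic trans-dibromocyclopropyl ketone (C10 methyl anti to the CBr2 bridge), via cis-epimeric adduct 7 (not isolated)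
Conditions: PhHgCBr3 (2.5 equiv), benzene, 80 °C; then DBU (0.2 equiv), CH2Cl2, rt
Reagents that add atoms: phenyl(tribromomethyl)mercury, BrC(Br)(Br)[Hg]c1ccccc1
Why: Seyferth's reagent transfers dibromocarbene thermally under neutral conditions, so the enolisable ketone survives a stereospecific cis cyclopropanation of C4=C5, and DBU then equilibrates C10 through the enolate so that the methyl sits anti to the CBr2 bridge, away from the endo bromine, which leaves the C10 hydrogen syn to C11 as step 7 requires.

Step 6
Reactants: 8 racemic trans-dibromocyclopropyl ketone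
Product: 9 racemic 8,8-dibromo-3,3-dimethoxy-2,6,6-trimethylspiro[bicyclo[5.1.0]octane-5,2′-[1,3]dioxolane] (C9 dimethyl ketal of 8)
Conditions: HC(OMe)3, MeOH, PPTS (cat.), rt
Reagents that add atoms: trimethyl orthoformate, COC(OC)OC; methanol, CO
Why: Acid-catalysed ketalisation driven by the orthoformate installs the deliberately more labile acyclic ketal at C9 while the dioxolane at C7, being the thermodynamically preferred cyclic ketal, does not exchange; no stereocentre changes.

Step 7
Reactants: 9 racemic dibromide bis-ketal
Product: 11 achiral 3,3-dimethoxy-2,6,6-trimethylspiro[tricyclo[5.1.0.0(2,8)]octane-5,2′-[1,3]dioxolane] (bridged bicyclobutane with central bond C4–C11 and exo H on C5 and exo methyl on C10), via bromolithio carbenoid 10 (not isolated)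
Conditions: MeLi (1.5 equiv), Et2O, −78 to 0 °C; basic alumina
Reagents that add atoms: none
Why: Bromine–lithium exchange gives a cyclopropylidene carbenoid that inserts into the syn tertiary C10–H bond with retention (the 1,3-insertion branch of the Doering–Moore–Skattebøl manifold, known for this ring system), forming C10–C11; the product has a mirror plane, so both enantiomers of 9 converge on one achiral compound.

Step 8
Reactants: 12 but-3-en-2-one; 13 2-(trifluoromethyl)benzenesulfonohydrazide
Product: 14 but-3-en-2-one N-[2-(trifluoromethyl)phenylsulfonyl]hydrazone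
Conditions: MeOH, 0 °C, 1 h; cold filtration, used at once
Reagents that add atoms: none
Why: Hydrazone condensation at the carbonyl is faster at low temperature than conjugate addition, and the product is used cold before it can cyclise to a pyrazoline.

Step 9
Reactants: 11 achiral bridged bicyclobutane bis-ketal; 14 sulfonylhydrazone
Product: 17 longipin-2-ene-7,9-dione 7-(ethylene ketal) 9-(dimethyl ketal) (single enantiomer; C5–H and C10–CH3 syn to the C1–C3 bridge), via hydrazone sodium salt 15 (not isolated), via 3-diazobut-1-ene 16 (not isolated)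
Conditions: NaH (3 equiv), Rh2(PTAD)4 (2 mol %, enantiomer giving 17 as drawn), CH2Cl2, −40 to 0 °C, 14 added in portions
Reagents that add atoms: none
Why: Proposed new method: the donor-type divalent-rhodium carbene generated from 16 is electrophilic at its remote CH2 carbon, and the electron-rich central C4–C11 bond of 11 donates into that carbon from its exposed face (the one not covered by the C6–C9 tether), which makes C1–C11 and turns C4 into a cyclobutyl cation flanked by an alkenyl–rhodium group; this alkenyl–metal carbon (C3) then bonds to C4 with loss of the catalyst and leaves the C2=C3 double bond. The closest known reaction type is the formal (3+3) cycloaddition of aryl- or acyl-substituted bicyclo[1.1.0]butanes with metal vinylcarbenes to bicyclo[3.1.1]heptenes, together with the vinylogous reactivity of rhodium vinylcarbenes. The six-membered ring (C11, C1, C2, C3, C4 and C5 or C10) closes in the second bond-forming event, an endo-mode attack of C3 on the C4 cation with the C2=C3 bond inside the new ring, so the process is a stepwise (3+3) annulation. C4 and C11 are enantiotopic in mirror-symmetric 11, so the chiral carboxylate ligands decide which bridgehead receives the CH2 terminus, and that one choice, with both new bonds forced onto the convex face by the tether, fixes C4, C5, C10 and C11 together. The step needs site selectivity between the bridgeheads from the catalyst and chemoselectivity for the σ-bond over C–H insertion and cation rearrangement; the substrate contributes a high-lying strained σ-bond, no competing π-nucleophile and ketal-masked carbonyls.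

Step 10
Reactants: 17 longipin-2-ene bis-ketal
Product: 18 longipin-2-ene-1,7,9-trione 7-(ethylene ketal) 9-(dimethyl ketal)
Conditions: Rh2(cap)4 (dirhodium tetracaprolactamate, 1 mol %), t-BuOOH (5 equiv, in decane), K2CO3, CH2Cl2, rt
Reagents that add atoms: tert-butyl hydroperoxide, CC(C)(C)OO
Why: Allylic oxidation by tert-butylperoxyl radicals converts the only secondary allylic CH2 (C1) into the enone, the α-pinene-to-verbenone type of conversion, and the basic medium spares both ketals.

Step 11
Reactants: 18 enone bis-ketal
Product: 19 longipin-2-ene-1,7,9-trione 7-(ethylene ketal) (C9 ketone free)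
Conditions: PPTS (0.1 equiv), acetone/H2O 10:1, rt
Reagents that add atoms: water, O
Why: Acid hydrolysis is selective because acyclic dimethyl ketals cleave orders of magnitude faster than dioxolanes, so only C9 is unmasked.

Step 12
Reactants: 19 1,9-dione 7-ketal
Product: 20 (9R)-1,9-dihydroxylongipin-2-en-7-one ethylene ketal (mixture of C1 epimers)
Conditions: (S)-Me-CBS (0.5 equiv), catecholborane (4 equiv), toluene, −78 to −20 °C; MeOH, aq NaOH
Reagents that add atoms: none
Why: In this Corey–Bakshi–Shibata reduction the oxazaborolidine treats quaternary C10 as the large and C8H2 as the small group and so delivers hydride to the face that gives the (9R) alcohol whatever the weak substrate bias, while the enone carbonyl is reduced as well (C1 configuration is of no consequence) and catecholborane does not hydroborate the alkene.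

Step 13
Reactants: 20 1,9-diol
Product: 21 (9R)-9-hydroxylongipin-2-ene-1,7-dione 7-(ethylene ketal)
Conditions: MnO2 (20 equiv), CH2Cl2, rt
Reagents that add atoms: none
Why: Manganese dioxide oxidises only the allylic C1 alcohol, which restores the enone and leaves the hindered saturated C9 alcohol.

Step 14
Reactants: 21 9-hydroxy enone; 22 3-methylbut-2-enoyl chloride
Product: 23 (9R)-9-(3-methylbut-2-enoyloxy)longipin-2-ene-1,7-dione 7-(ethylene ketal)
Conditions: DMAP (0.3 equiv), pyridine, CH2Cl2, 0 to 40 °C
Reagents that add atoms: none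
Why: DMAP-catalysed acylation esterifies the secondary alcohol with retention at C9, and pyridine as the only base avoids vinylketene formation and hence deconjugation of the senecioyl group.

Step 15
Reactants: 23 9-senecioate 7-ketal
Product: 24 (9R)-9-(3-methylbut-2-enoyloxy)longipin-2-ene-1,7-dione
Conditions: TsOH·H2O (0.2 equiv), acetone/H2O 10:1, 45 °C
Reagents that add atoms: water, O
Why: Acid-catalysed dioxolane hydrolysis frees the C7 ketone, and the enone, the ester and the resulting β-acyloxy ketone all tolerate the mild acid.

Step 16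
Reactants: 24 1,7-dione 9-senecioate
Product: 25 (7R,9R)-1,7-dihydroxylongipin-2-en-9-yl 3-methylbut-2-enoate (mixture of C1 epimers)
Conditions: (S)-Me-CBS (0.5 equiv), catecholborane (4 equiv), toluene, −78 to −20 °C; MeOH, pH 7 buffer
Reagents that add atoms: none
Why: A second Corey–Bakshi–Shibata reduction with the same catalyst reads quaternary C6 as the large and C8H2 as the small group and gives the (7R) alcohol, anti to the C9 ester, while the enoate is inert and C1 is reduced again.

Step 17
Reactants: 25 1,7-diol 9-senecioate
Product: 26 (7R,9R)-7-hydroxy-1-oxolongipin-2-en-9-yl 3-methylbut-2-enoate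
Conditions: MnO2 (20 equiv), CH2Cl2, rt
Reagents that add atoms: none
Why: Selective manganese dioxide oxidation of the allylic C1 alcohol regenerates the enone without touching the neopentyl C7 alcohol.

Step 18
Reactants: 26 7-hydroxy enone 9-senecioate; 27 3-methylbutanoyl chloride
Product: 28 (7R,9R)-7-(3-methylbutanoyloxy)-9-(3-methylbut-2-enoyloxy)longipin-2-en-1-one (CNP0335239.1)
Conditions: DMAP (0.5 equiv), pyridine, CH2Cl2, rt to 40 °C
Reagents that add atoms: none
Why: DMAP-catalysed acylation of the hindered C7 alcohol proceeds with retention and should outrun acyl migration from C9 under these non-equilibrating conditions, completing the target.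

Compound list
1 | furan | c1ccoc1 | starting material
2 | 3-bromo-3-methylbutan-2-one | CC(=O)C(C)(C)Br | starting material
3 | racemic 2,2-dimethyl-8-oxabicyclo[3.2.1]oct-6-en-3-one | O=C1C[C@H]2C=C[C@H](O2)C1(C)C | intermediate
4 | racemic 3,3-ethylenedioxy-2,2-dimethyl-8-oxabicyclo[3.2.1]oct-6-ene | C1[C@H]2C=C[C@H](O2)C(C)(C)C13OCCO3 | intermediate
5 | racemic cis-6,6,9-trimethyl-1,4-dioxaspiro[4.6]undec-7-en-10-ol | O[C@H]1CC2(OCCO2)C(C)(C)C=C[C@H]1C | intermediate
6 | racemic 6,6,9-trimethyl-1,4-dioxaspiro[4.6]undec-7-en-10-one | O=C1CC2(OCCO2)C(C)(C)C=C[C@H]1C | intermediate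
7 | racemic 8,8-dibromo-2,6,6-trimethylspiro[bicyclo[5.1.0]octane-5,2′-[1,3]dioxolan]-3-one, 2-methyl syn to CBr2 | O=C1CC2(OCCO2)C(C)(C)[C@@H]3C(Br)(Br)[C@@H]3[C@@H]1C | intermediate
8 | racemic 8,8-dibromo-2,6,6-trimethylspiro[bicyclo[5.1.0]octane-5,2′-[1,3]dioxolan]-3-one, 2-methyl anti to CBr2 | O=C1CC2(OCCO2)C(C)(C)[C@@H]3C(Br)(Br)[C@@H]3[C@H]1C | intermediate
9 | racemic 8,8-dibromo-3,3-dimethoxy-2,6,6-trimethylspiro[bicyclo[5.1.0]octane-5,2′-[1,3]dioxolane], 2-methyl anti to CBr2 | COC1(OC)CC2(OCCO2)C(C)(C)[C@@H]3C(Br)(Br)[C@@H]3[C@H]1C | intermediate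
10 | 8-bromo-8-lithio carbenoid derived from 9 | COC1(OC)CC2(OCCO2)C(C)(C)[C@@H]3C([Li])(Br)[C@@H]3[C@H]1C | intermediate
11 | achiral 3,3-dimethoxy-2,6,6-trimethylspiro[tricyclo[5.1.0.0(2,8)]octane-5,2′-[1,3]dioxolane] (endo-bridged bicyclobutane, central bond C4–C11) | [C@@H]12[C@H]3C(C)(C)C4(OCCO4)CC(OC)(OC)[C@]1(C)[C@@H]23 | intermediate
12 | but-3-en-2-one | CC(=O)C=C | starting material
13 | 2-(trifluoromethyl)benzenesulfonohydrazide | NNS(=O)(=O)c1ccccc1C(F)(F)F | starting material
14 | but-3-en-2-one N-[2-(trifluoromethyl)phenylsulfonyl]hydrazone | CC(C=C)=NNS(=O)(=O)c1ccccc1C(F)(F)F | intermediate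
15 | sodium salt of hydrazone 14 | CC(C=C)=N[N-]S(=O)(=O)c1ccccc1C(F)(F)F.[Na+] | intermediate
16 | 3-diazobut-1-ene | C=CC(C)=[N+]=[N-] | intermediate
17 | longipin-2-ene-7,9-dione 7-(ethylene ketal) 9-(dimethyl ketal) | COC1(OC)CC4(OCCO4)C(C)(C)[C@@H]2[C@H]3CC=C(C)[C@@H]2[C@]31C | intermediate
18 | longipin-2-ene-1,7,9-trione 7-(ethylene ketal) 9-(dimethyl ketal) | COC1(OC)CC4(OCCO4)C(C)(C)[C@@H]2[C@H]3C(=O)C=C(C)[C@@H]2[C@]31C | intermediate
19 | longipin-2-ene-1,7,9-trione 7-(ethylene ketal) | O=C1CC4(OCCO4)C(C)(C)[C@@H]2[C@H]3C(=O)C=C(C)[C@@H]2[C@]31C | intermediate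
20 | (9R)-1,9-dihydroxylongipin-2-en-7-one ethylene ketal, C1 epimers | O[C@@H]1CC4(OCCO4)C(C)(C)[C@@H]2[C@H]3C(O)C=C(C)[C@@H]2[C@]31C | intermediate
21 | (9R)-9-hydroxylongipin-2-ene-1,7-dione 7-(ethylene ketal) | O[C@@H]1CC4(OCCO4)C(C)(C)[C@@H]2[C@H]3C(=O)C=C(C)[C@@H]2[C@]31C | intermediate
22 | 3-methylbut-2-enoyl chloride | CC(C)=CC(=O)Cl | starting material
23 | (9R)-9-(3-methylbut-2-enoyloxy)longipin-2-ene-1,7-dione 7-(ethylene ketal) | CC(C)=CC(=O)O[C@@H]1CC4(OCCO4)C(C)(C)[C@@H]2[C@H]3C(=O)C=C(C)[C@@H]2[C@]31C | intermediate
24 | (9R)-9-(3-methylbut-2-enoyloxy)longipin-2-ene-1,7-dione | CC(C)=CC(=O)O[C@@H]1CC(=O)C(C)(C)[C@@H]2[C@H]3C(=O)C=C(C)[C@@H]2[C@]31C | intermediate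
25 | (7R,9R)-1,7-dihydroxylongipin-2-en-9-yl 3-methylbut-2-enoate, C1 epimers | CC(C)=CC(=O)O[C@@H]1C[C@@H](O)C(C)(C)[C@@H]2[C@H]3C(O)C=C(C)[C@@H]2[C@]31C | intermediate
26 | (7R,9R)-7-hydroxy-1-oxolongipin-2-en-9-yl 3-methylbut-2-enoate | CC(C)=CC(=O)O[C@@H]1C[C@@H](O)C(C)(C)[C@@H]2[C@H]3C(=O)C=C(C)[C@@H]2[C@]31C | intermediate
27 | 3-methylbutanoyl chloride | CC(C)CC(=O)Cl | starting material
28 | (7R,9R)-7-(3-methylbutanoyloxy)-9-(3-methylbut-2-enoyloxy)longipin-2-en-1-one (CNP0335239.1) | CC(C)=CC(=O)O[C@@H]1C[C@@H](OC(=O)CC(C)C)C(C)(C)[C@@H]2[C@H]3C(=O)C=C(C)[C@@H]2[C@]31C | target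

Total step count: 18. Longest linear sequence: 17 steps (steps 1–7 and 9–18; step 8 is a one-step branch).

Steps most likely to fail

Step 9 (new method). The carbene may be lost to dimerisation, to cyclisation of 16 into a pyrazole or to C–H insertion. The C4 cation may rearrange before the ring closes, the rhodium catalyst may isomerise 11 to dienes, or the two bridgeheads may not be told apart.

Step 7. The carbenoid may open to a strained cyclic allene that dimerises, or insert into a methyl C–H bond, faster than it inserts into the C10–H bond, which the neighbouring ketal deactivates inductively. The fallback sets out from 6 and comes back at 11, bypassing steps 5–7. The dienolate of 6 (LiN(i-Pr)2, −78 °C) is hydroxymethylated at C10 with formaldehyde to the C10-hydroxymethyl ketone F1. Ketalisation as in step 6 gives the dimethyl ketal alcohol F2, Dess–Martin oxidation gives the neopentyl aldehyde F3, and tosylhydrazide gives the tosylhydrazone F4. Aprotic Bamford–Stevens decomposition of its sodium salt (NaH, diglyme, 140 °C) generates the allylcarbene at C11, which adds across C4=C5 on its own face (the intramolecular cyclopropanation route from allylcarbenes to bicyclobutanes) and gives 11.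

Step 3. Carbolithiation may occur at the wrong alkene carbon (C4), which breaks the C9–O instead of the C5–O bond, or methyllithium may add too sluggishly. The fallback sets out from 2 and comes back at 6; it brings the methyl in with the diene. The (4+3) cycloaddition of 2 with 3-methylfuran, in which the more nucleophilic furan C2 should bond to the unhindered CH2 terminus of the oxyallyl cation, gives the 2,2,6-trimethyl cycloadduct F5. Ketalisation as in step 2 gives the ethylene ketal F6. Nickel-catalysed hydroalumination (Ni(cod)2, i-Bu2AlH) places aluminium on the unsubstituted alkene carbon C4 and hydrogen on C10, and β-alkoxide elimination of the C5–O bond gives the trans-cycloheptenol F7. Dess–Martin oxidation then gives 6.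

Further compounds
F1 | step 7 | racemic C10-hydroxymethyl ketone, 9-(hydroxymethyl)-6,6,9-trimethyl-1,4-dioxaspiro[4.6]undec-7-en-10-one | O=C1CC2(OCCO2)C(C)(C)C=C[C@]1(C)CO
F2 | step 7 | racemic dimethyl ketal alcohol derived from F1 | COC1(OC)CC2(OCCO2)C(C)(C)C=C[C@]1(C)CO
F3 | step 7 | racemic neopentyl aldehyde derived from F2 | COC1(OC)CC2(OCCO2)C(C)(C)C=C[C@]1(C)C=O
F4 | step 7 | racemic tosylhydrazone of F3 | COC1(OC)CC2(OCCO2)C(C)(C)C=C[C@]1(C)C=NNS(=O)(=O)c1ccc(C)cc1
F5 | step 3 | racemic 2,2,6-trimethyl-8-oxabicyclo[3.2.1]oct-6-en-3-one | O=C1C[C@H]2C(C)=C[C@H](O2)C1(C)C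
F6 | step 3 | racemic ethylene ketal of F5 | C1[C@H]2C(C)=C[C@H](O2)C(C)(C)C13OCCO3
F7 | step 3 | racemic trans-6,6,9-trimethyl-1,4-dioxaspiro[4.6]undec-7-en-10-ol | O[C@H]1CC2(OCCO2)C(C)(C)C=C[C@@H]1C
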